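The route rests on disconnecting the O1–C8a aryl ether bond of ring C while C4 is still a silyl-protected carbinol, so that the hydrogen at C3 has no carbonyl beside it and is not acidic. A single copper-catalysed intramolecular C–O coupling between a primary alcohol and the ring A bromide then closes ring C under carbonate base with the (3R) centre untouched. The precursor is a syn 2-aryl-3-(2-bromoaryl)-3-silyloxypropan-1-ol, made by an Evans aldol between the ring B arylacetyl imide and a pentasubstituted ring A bromobenzaldehyde. Desilylation, oxidation at C4 and removal of the methoxymethyl ethers complete the target.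

Key step: step 11

Remark (locants and abbreviations): O1, C2, C3, C4, C4a, C5 to C8 and C8a are the locants of the 3-arylchroman-4-one core; ring A is the benzo ring, ring B the 3-aryl group, ring C the oxygen heterocycle; prenyl = 3-methylbut-2-en-1-yl, MOM = methoxymethyl.
Assumption: all compounds marked as starting material in the compound list are taken as commercial.
Remark (design): the C4 oxygen is carried as a triisopropylsilyl ether, because a smaller silyl group on the secondary oxygen of a 1,3-diol can shift to the primary alkoxide under carbonate at 100 °C and would then mask the nucleophile of the ring closure; the (S)-configured auxiliary is the one that leads to (3R).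

Step 1
Reactants: 1 5-bromoresorcinol (5-bromobenzene-1,3-diol)
Product: 2 5-bromo-2-iodobenzene-1,3-diol
Conditions: I2 (1.05 equiv), NaHCO3, THF–H2O, 0 °C
Reagents that add atoms: iodine, II
Why: Electrophilic aromatic iodination of the phenoxide in aqueous bicarbonate goes to the carbon between the two hydroxyl groups, as is known for resorcinol and 5-substituted resorcinols, and the bromine shields the other two positions further, so the later prenyl site is fixed without relying on the regiochemistry of a deprotonation.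

Step 2
Reactants: 2 5-bromo-2-iodobenzene-1,3-diol
Product: 3 5-bromo-2-iodo-1,3-bis(methoxymethoxy)benzene
Conditions: MOMCl, iPr2NEt, CH2Cl2, 0 °C → rt
Reagents that add atoms: chloromethyl methyl ether, COCCl
Why: Base-mediated O-alkylation of both phenols (Williamson-type formation of the acetal ethers) gives protecting groups that withstand organolithium, carbonate and fluoride reagents and are removed only by acid at the end.

Step 3
Reactants: 3 5-bromo-2-iodo-1,3-bis(methoxymethoxy)benzene; 4 prenyl bromide (1-bromo-3-methylbut-2-ene)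
Product: 6 5-bromo-1,3-bis(methoxymethoxy)-2-(3-methylbut-2-en-1-yl)benzene, via aryllithium 5 (not isolated)
Conditions: n-BuLi (1.05 equiv), THF, −78 °C; then 4 (1.5 equiv), −78 → 0 °C
Reagents that add atoms: none
Why: Iodine–lithium exchange is much faster than bromine–lithium exchange at −78 °C, so only the carbon between the two ethers is metallated, and aryllithium 5 then displaces bromide at the primary carbon of 4 (SN2 allylation) to give the linear prenyl group.

Step 4
Reactants: 6 5-bromo-1,3-bis(methoxymethoxy)-2-(3-methylbut-2-en-1-yl)benzene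
Product: 8 6-bromo-2,4-bis(methoxymethoxy)-3-(3-methylbut-2-en-1-yl)benzaldehyde, via aryllithium 7 (not isolated)
Conditions: LiN(iPr)2 (1.2 equiv), THF, −78 °C; then DMF, −78 → −20 °C; aq. NH4Cl
Reagents that add atoms: N,N-dimethylformamide, CN(C)C=O
Why: Directed ortho-metallation by the amide base, which does not exchange the bromine, removes one of the two equivalent ring hydrogens, each flanked and acidified by bromine and a methoxymethoxy group, and aryllithium 7 is formylated by DMF (Bouveault-type formylation).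

Step 5
Reactants: 9 3-bromo-4-hydroxyphenylacetic acid
Product: 10 methoxymethyl [3-bromo-4-(methoxymethoxy)phenyl]acetate
Conditions: MOMCl (2.5 equiv), iPr2NEt, CH2Cl2, 0 °C → rt
Reagents that add atoms: chloromethyl methyl ether, COCCl
Why: Double O-alkylation converts the phenol into its acetal ether and the acid into the methoxymethyl ester in one operation, which removes both acidic protons before the cross-coupling.

Step 6
Reactants: 10 methoxymethyl [3-bromo-4-(methoxymethoxy)phenyl]acetate; 11 prenylboronic acid pinacol ester (4,4,5,5-tetramethyl-2-(3-methylbut-2-en-1-yl)-1,3,2-dioxaborolane)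
Product: 13 [4-(methoxymethoxy)-3-(3-methylbut-2-en-1-yl)phenyl]acetic acid, via methoxymethyl ester 12 (not isolated)
Conditions: PdCl2(dppf) (5 mol %), CsF (3 equiv), THF, 65 °C; then LiOH, MeOH–H2O, rt; dilute HCl to pH 4, 0 °C
Reagents that add atoms: lithium hydroxide, [Li+].[OH-]
Why: Suzuki–Miyaura coupling of the aryl bromide with the allylic boronate under PdCl2(dppf) and fluoride, conditions known to give the linear α-coupled prenyl arene, is followed by saponification of the labile ester 12 in the same flask.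

Step 7
Reactants: 13 [4-(methoxymethoxy)-3-(3-methylbut-2-en-1-yl)phenyl]acetic acid; 14 (S)-4-benzyl-1,3-oxazolidin-2-one
Product: 16 (4S)-4-benzyl-3-{[4-(methoxymethoxy)-3-(3-methylbut-2-en-1-yl)phenyl]acetyl}-1,3-oxazolidin-2-one, via mixed pivalic anhydride 15 (not isolated)
Conditions: t-BuCOCl, Et3N, THF, −20 °C; then LiCl, 14, −20 °C → rt
Reagents that add atoms: none
Why: N-Acylation of the oxazolidinone by the mixed anhydride 15 under LiCl and Et3N transfers the arylacetyl group, because the hindered pivaloyl carbonyl is not attacked.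

Step 8
Reactants: 16 the ring B arylacetyl imide; 8 6-bromo-2,4-bis(methoxymethoxy)-3-(3-methylbut-2-en-1-yl)benzaldehyde
Product: 18 (4S)-4-benzyl-3-[(2S,3S)-3-[6-bromo-2,4-bis(methoxymethoxy)-3-(3-methylbut-2-en-1-yl)phenyl]-3-hydroxy-2-[4-(methoxymethoxy)-3-(3-methylbut-2-en-1-yl)phenyl]propanoyl]-1,3-oxazolidin-2-one, via boron enolate 17 (not isolated)
Conditions: Bu2BOTf (1.2 equiv), iPr2NEt, CH2Cl2, −78 → 0 °C; then 8, −78 → 0 °C; pH 7 buffer, MeOH, H2O2, 0 °C
Reagents that add atoms: none
Why: Evans syn aldol, in which soft enolisation gives the (Z)-boron enolate 17 and this adds to the aldehyde through a Zimmerman–Traxler chair on the face away from the benzyl group of the (S)-auxiliary with the two imide carbonyls opposed, should set (2S) at the future C3 and (3S) at the future C4.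

Step 9
Reactants: 18 the syn aldol adduct
Product: 19 (4S)-4-benzyl-3-[(2S,3S)-3-[6-bromo-2,4-bis(methoxymethoxy)-3-(3-methylbut-2-en-1-yl)phenyl]-2-[4-(methoxymethoxy)-3-(3-methylbut-2-en-1-yl)phenyl]-3-[(triisopropylsilyl)oxy]propanoyl]-1,3-oxazolidin-2-one
Conditions: iPr3SiOTf (1.5 equiv), 2,6-lutidine, CH2Cl2, 0 °C → rt
Reagents that add atoms: triisopropylsilyl trifluoromethanesulfonate, CC(C)[Si](C(C)C)(C(C)C)OS(=O)(=O)C(F)(F)F
Why: Silylation of the hindered secondary carbinol with a silyl triflate and a hindered pyridine base is mild enough to avoid retro-aldol cleavage and epimerisation of the α-aryl centre, and gives a silyl ether that does not migrate to a neighbouring alkoxide.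

Step 10
Reactants: 19 the silylated aldol imide
Product: 20 (2R,3S)-3-[6-bromo-2,4-bis(methoxymethoxy)-3-(3-methylbut-2-en-1-yl)phenyl]-2-[4-(methoxymethoxy)-3-(3-methylbut-2-en-1-yl)phenyl]-3-[(triisopropylsilyl)oxy]propan-1-ol
Conditions: LiBH4 (2 equiv), H2O (1.1 equiv), Et2O–THF, 0 °C → rt
Reagents that add atoms: none
Why: Reductive cleavage of the N-acyl oxazolidinone by LiBH4 delivers hydride to the exocyclic imide carbonyl and should give the primary alcohol without touching the two stereocentres, the aryl bromide or the double bonds, with recovery of the auxiliary.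

Step 11
Reactants: 20 the syn bromo alcohol
Product: 21 (3R,4S)-5,7-bis(methoxymethoxy)-3-[4-(methoxymethoxy)-3-(3-methylbut-2-en-1-yl)phenyl]-6-(3-methylbut-2-en-1-yl)-4-[(triisopropylsilyl)oxy]chromane (3,4-trans)
Conditions: CuI (10 mol %), 3,4,7,8-tetramethyl-1,10-phenanthroline (20 mol %), Cs2CO3 (2 equiv), toluene (0.05 M), 100 °C, argon
Reagents that add atoms: none
Why: Cs2CO3 turns the primary hydroxyl into an alkoxide that binds the phenanthroline complex of CuI (monovalent copper); this copper alkoxide inserts into the C8a–Br bond held beside it to give a trivalent copper aryl alkoxide, and reductive elimination forms the O1–C8a bond and returns the catalyst. The closest known reaction type is the intramolecular Ullmann-type O-arylation of aliphatic alcohols with aryl bromides under copper and phenanthroline ligands, which gives chromans. Ring C closes in a six-membered exo mode, O1 attacking the sp2 carbon C8a while the leaving C–Br bond lies outside the new ring. No stereocentre is formed, and C3 and C4 are carried through unchanged because at the carbinol oxidation level the C3 hydrogen is not acidic toward carbonate. The step needs selectivity for the primary oxygen and against silyl transfer: the C4 oxygen is blocked by a bulky, non-migrating triisopropylsilyl group and could in any case only close a four-membered ring, and both methoxymethoxy groups are meta to C8a, so the C–Br bond is not deactivated by resonance.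

Step 12
Reactants: 21 the trans silyl ether
Product: 22 (3R,4S)-5,7-bis(methoxymethoxy)-3-[4-(methoxymethoxy)-3-(3-methylbut-2-en-1-yl)phenyl]-6-(3-methylbut-2-en-1-yl)chroman-4-ol
Conditions: Bu4NF (3 equiv), THF, rt → 45 °C
Reagents that add atoms: none
Why: Fluoride-induced cleavage of the Si–O bond (desilylation) frees the C4 carbinol, and the basic fluoride is harmless because C3 still has no carbonyl next to it.

Step 13
Reactants: 22 the chroman-4-ol
Product: 23 (3R)-5,7-bis(methoxymethoxy)-3-[4-(methoxymethoxy)-3-(3-methylbut-2-en-1-yl)phenyl]-6-(3-methylbut-2-en-1-yl)chroman-4-one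
Conditions: Dess–Martin periodinane (1.5 equiv), NaHCO3 (solid), CH2Cl2, 0 °C → rt; work-up at pH 7
Reagents that add atoms: none
Why: Dess–Martin oxidation of the secondary benzylic alcohol under buffered, nearly neutral conditions should give the ketone without enolisation toward C3 and without attack on the prenyl double bonds.

Step 14
Reactants: 23 the tris(methoxymethyl) ether of the target
Product: 24 (3R)-5,7-dihydroxy-3-[4-hydroxy-3-(3-methylbut-2-en-1-yl)phenyl]-6-(3-methylbut-2-en-1-yl)chroman-4-one (target)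
Conditions: HCl (about 1 M in MeOH), THF–MeOH, 0 °C → rt; work-up with pH 6 phosphate buffer
Reagents that add atoms: none
Why: Acid-catalysed methanolysis of the three aryl methoxymethyl acetals (acetal exchange to dimethoxymethane) is run in dilute acid without heating and with a weakly acidic work-up, so that enolisation at C3 and cyclisation of the phenols onto the prenyl groups should stay slower than the deprotection.

Compound list
1 | 5-bromoresorcinol (5-bromobenzene-1,3-diol) | Oc1cc(O)cc(Br)c1 | starting material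
2 | 5-bromo-2-iodobenzene-1,3-diol | Oc1cc(Br)cc(O)c1I | intermediate
3 | 5-bromo-2-iodo-1,3-bis(methoxymethoxy)benzene | COCOc1cc(Br)cc(OCOC)c1I | intermediate
4 | prenyl bromide (1-bromo-3-methylbut-2-ene) | CC(C)=CCBr | starting material
5 | [4-bromo-2,6-bis(methoxymethoxy)phenyl]lithium | [Li]c1c(OCOC)cc(Br)cc1OCOC | intermediate (not isolated)
6 | 5-bromo-1,3-bis(methoxymethoxy)-2-(3-methylbut-2-en-1-yl)benzene | COCOc1cc(Br)cc(OCOC)c1CC=C(C)C | intermediate
7 | [6-bromo-2,4-bis(methoxymethoxy)-3-(3-methylbut-2-en-1-yl)phenyl]lithium | [Li]c1c(Br)cc(OCOC)c(CC=C(C)C)c1OCOC | intermediate (not isolated)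
8 | 6-bromo-2,4-bis(methoxymethoxy)-3-(3-methylbut-2-en-1-yl)benzaldehyde | O=Cc1c(Br)cc(OCOC)c(CC=C(C)C)c1OCOC | intermediate
9 | 3-bromo-4-hydroxyphenylacetic acid | OC(=O)Cc1ccc(O)c(Br)c1 | starting material
10 | methoxymethyl [3-bromo-4-(methoxymethoxy)phenyl]acetate | COCOC(=O)Cc1ccc(OCOC)c(Br)c1 | intermediate
11 | prenylboronic acid pinacol ester (4,4,5,5-tetramethyl-2-(3-methylbut-2-en-1-yl)-1,3,2-dioxaborolane) | CC(C)=CCB1OC(C)(C)C(C)(C)O1 | starting material
12 | methoxymethyl [4-(methoxymethoxy)-3-(3-methylbut-2-en-1-yl)phenyl]acetate | COCOC(=O)Cc1ccc(OCOC)c(CC=C(C)C)c1 | intermediate (not isolated)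
13 | [4-(methoxymethoxy)-3-(3-methylbut-2-en-1-yl)phenyl]acetic acid | OC(=O)Cc1ccc(OCOC)c(CC=C(C)C)c1 | intermediate
14 | (S)-4-benzyl-1,3-oxazolidin-2-one | O=C1OC[C@H](Cc2ccccc2)N1 | starting material
15 | 2,2-dimethylpropanoic [4-(methoxymethoxy)-3-(3-methylbut-2-en-1-yl)phenyl]acetic anhydride | CC(C)(C)C(=O)OC(=O)Cc1ccc(OCOC)c(CC=C(C)C)c1 | intermediate (not isolated)
16 | (4S)-4-benzyl-3-{[4-(methoxymethoxy)-3-(3-methylbut-2-en-1-yl)phenyl]acetyl}-1,3-oxazolidin-2-one | O=C1OC[C@H](Cc2ccccc2)N1C(=O)Cc1ccc(OCOC)c(CC=C(C)C)c1 | intermediate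
17 | (4S)-4-benzyl-3-{(Z)-1-[(dibutylboranyl)oxy]-2-[4-(methoxymethoxy)-3-(3-methylbut-2-en-1-yl)phenyl]ethenyl}-1,3-oxazolidin-2-one | CCCCB(CCCC)O/C(=C\c1ccc(OCOC)c(CC=C(C)C)c1)N1[C@@H](Cc2ccccc2)COC1=O | intermediate (not isolated)
18 | (4S)-4-benzyl-3-[(2S,3S)-3-[6-bromo-2,4-bis(methoxymethoxy)-3-(3-methylbut-2-en-1-yl)phenyl]-3-hydroxy-2-[4-(methoxymethoxy)-3-(3-methylbut-2-en-1-yl)phenyl]propanoyl]-1,3-oxazolidin-2-one | O=C1OC[C@H](Cc2ccccc2)N1C(=O)[C@@H](c1ccc(OCOC)c(CC=C(C)C)c1)[C@H](O)c1c(Br)cc(OCOC)c(CC=C(C)C)c1OCOC | intermediate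
19 | (4S)-4-benzyl-3-[(2S,3S)-3-[6-bromo-2,4-bis(methoxymethoxy)-3-(3-methylbut-2-en-1-yl)phenyl]-2-[4-(methoxymethoxy)-3-(3-methylbut-2-en-1-yl)phenyl]-3-[(triisopropylsilyl)oxy]propanoyl]-1,3-oxazolidin-2-one | O=C1OC[C@H](Cc2ccccc2)N1C(=O)[C@@H](c1ccc(OCOC)c(CC=C(C)C)c1)[C@H](O[Si](C(C)C)(C(C)C)C(C)C)c1c(Br)cc(OCOC)c(CC=C(C)C)c1OCOC | intermediate
20 | (2R,3S)-3-[6-bromo-2,4-bis(methoxymethoxy)-3-(3-methylbut-2-en-1-yl)phenyl]-2-[4-(methoxymethoxy)-3-(3-methylbut-2-en-1-yl)phenyl]-3-[(triisopropylsilyl)oxy]propan-1-ol | CC(C)=CCc1cc([C@@H]([C@H](O[Si](C(C)C)(C(C)C)C(C)C)c2c(Br)cc(OCOC)c(CC=C(C)C)c2OCOC)CO)ccc1OCOC | intermediate (precursor of the key step)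
21 | (3R,4S)-5,7-bis(methoxymethoxy)-3-[4-(methoxymethoxy)-3-(3-methylbut-2-en-1-yl)phenyl]-6-(3-methylbut-2-en-1-yl)-4-[(triisopropylsilyl)oxy]chromane | CC(C)=CCc1cc([C@@H]2COc3cc(OCOC)c(CC=C(C)C)c(OCOC)c3[C@H]2O[Si](C(C)C)(C(C)C)C(C)C)ccc1OCOC | intermediate (product of the key step)
22 | (3R,4S)-5,7-bis(methoxymethoxy)-3-[4-(methoxymethoxy)-3-(3-methylbut-2-en-1-yl)phenyl]-6-(3-methylbut-2-en-1-yl)chroman-4-ol | CC(C)=CCc1cc([C@@H]2COc3cc(OCOC)c(CC=C(C)C)c(OCOC)c3[C@H]2O)ccc1OCOC | intermediate
23 | (3R)-5,7-bis(methoxymethoxy)-3-[4-(methoxymethoxy)-3-(3-methylbut-2-en-1-yl)phenyl]-6-(3-methylbut-2-en-1-yl)chroman-4-one | CC(C)=CCc1cc([C@@H]2COc3cc(OCOC)c(CC=C(C)C)c(OCOC)c3C2=O)ccc1OCOC | intermediate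
24 | (3R)-5,7-dihydroxy-3-[4-hydroxy-3-(3-methylbut-2-en-1-yl)phenyl]-6-(3-methylbut-2-en-1-yl)chroman-4-one | CC(C)=CCc1cc([C@@H]2COc3cc(O)c(CC=C(C)C)c(O)c3C2=O)ccc1O | target

Total step count: 14
Longest linear sequence: 11 steps (steps 1 to 4, then 8 to 14); the ring B branch (steps 5 to 7) joins at step 8.

Steps most likely to fail

Step 11 (key step). The copper alkoxide may insert too slowly into the crowded C8a–Br bond, so that reduction of the bromide or decomposition on long heating takes over. The fallback sets out from 20 and comes back at 21, and it closes ring C from the other side, forming the O1–C2 bond last. Miyaura borylation of 20 (B2pin2, PdCl2(dppf), KOAc, dioxane, 85 °C) should give the aryl pinacol boronate F1. Oxidation with NaBO3·4H2O in THF–water should give the C8a phenol F2. A Mitsunobu cyclisation (PPh3, diisopropyl azodicarboxylate, THF, 0 °C), in which the phenol attacks the activated primary carbinol, should then give 21 with both stereocentres untouched.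

Step 8. Addition of the boron enolate to the doubly ortho-substituted, electron-rich aldehyde may be sluggish, and reversal of the aldol on long reaction times would erode conversion and syn selectivity. The fallback sets out from 13 and comes back at 20. Coupling of 13 with (S)-4-benzyl-1,3-thiazolidine-2-thione (EDC·HCl, 4-dimethylaminopyridine, CH2Cl2) should give the N-acyl thiazolidinethione F3. Soft enolisation with TiCl4, iPr2NEt and N-methylpyrrolidinone in CH2Cl2 at −78 °C and addition of 8 uses a more reactive titanium enolate and should give the syn aldol F4 with the same (2S,3S) configuration. Silylation (iPr3SiOTf, 2,6-lutidine) should give the silyl ether F5, and LiBH4 in Et2O at 0 °C should remove the auxiliary to give 20.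

Step 14. During the hours of exposure to protic acid the ketone may enolise toward C3, which erodes the configuration, or a phenol may add to a neighbouring prenyl double bond. The fallback sets out from 23 and comes back at 24 and makes no new compound (F0). It replaces solvolysis by a thiol-assisted Lewis acid dealkylation in an aprotic medium: ZnBr2 (1 equiv per ether) and n-PrSH (2 equiv per ether) in CH2Cl2 at 0 °C for a few minutes. The Lewis acid activates each acetal and the thiol takes over the methoxymethyl group, so the contact time is minutes at low temperature without Brønsted acid or base.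

Further compounds
F1 | step 11 | (2R,3S)-3-[2,4-bis(methoxymethoxy)-3-(3-methylbut-2-en-1-yl)-6-(4,4,5,5-tetramethyl-1,3,2-dioxaborolan-2-yl)phenyl]-2-[4-(methoxymethoxy)-3-(3-methylbut-2-en-1-yl)phenyl]-3-[(triisopropylsilyl)oxy]propan-1-ol | CC(C)=CCc1cc([C@@H]([C@H](O[Si](C(C)C)(C(C)C)C(C)C)c2c(B3OC(C)(C)C(C)(C)O3)cc(OCOC)c(CC=C(C)C)c2OCOC)CO)ccc1OCOC
F2 | step 11 | (2R,3S)-3-[6-hydroxy-2,4-bis(methoxymethoxy)-3-(3-methylbut-2-en-1-yl)phenyl]-2-[4-(methoxymethoxy)-3-(3-methylbut-2-en-1-yl)phenyl]-3-[(triisopropylsilyl)oxy]propan-1-ol | CC(C)=CCc1cc([C@@H]([C@H](O[Si](C(C)C)(C(C)C)C(C)C)c2c(O)cc(OCOC)c(CC=C(C)C)c2OCOC)CO)ccc1OCOC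
F3 | step 8 | (4S)-4-benzyl-3-{[4-(methoxymethoxy)-3-(3-methylbut-2-en-1-yl)phenyl]acetyl}-1,3-thiazolidine-2-thione | S=C1SC[C@H](Cc2ccccc2)N1C(=O)Cc1ccc(OCOC)c(CC=C(C)C)c1
F4 | step 8 | (4S)-4-benzyl-3-[(2S,3S)-3-[6-bromo-2,4-bis(methoxymethoxy)-3-(3-methylbut-2-en-1-yl)phenyl]-3-hydroxy-2-[4-(methoxymethoxy)-3-(3-methylbut-2-en-1-yl)phenyl]propanoyl]-1,3-thiazolidine-2-thione | S=C1SC[C@H](Cc2ccccc2)N1C(=O)[C@@H](c1ccc(OCOC)c(CC=C(C)C)c1)[C@H](O)c1c(Br)cc(OCOC)c(CC=C(C)C)c1OCOC
F5 | step 8 | (4S)-4-benzyl-3-[(2S,3S)-3-[6-bromo-2,4-bis(methoxymethoxy)-3-(3-methylbut-2-en-1-yl)phenyl]-2-[4-(methoxymethoxy)-3-(3-methylbut-2-en-1-yl)phenyl]-3-[(triisopropylsilyl)oxy]propanoyl]-1,3-thiazolidine-2-thione | S=C1SC[C@H](Cc2ccccc2)N1C(=O)[C@@H](c1ccc(OCOC)c(CC=C(C)C)c1)[C@H](O[Si](C(C)C)(C(C)C)C(C)C)c1c(Br)cc(OCOC)c(CC=C(C)C)c1OCOC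
F0 | step 14 | none | none
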